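## Retrosynthetic overview
1. The pyranone ring of (2S)-sigmoidin A (**15**) is closed last. A chalcone isomerase (isomerase class) does an enantioselective intramolecular oxa-Michael closure of pentahydroxy-diprenylchalcone **14**. This sets C2 (S), the only stereocenter.
2. **14** comes from Pd(0) removal of four allyl ethers in **13**. **13** comes from a Claisen–Schmidt condensation of aryl aldehyde **10** with acetophenone **12**.
3. The B-ring aldehyde **10** carries its prenyls as allyl groups that are converted by cross-metathesis. Those allyl groups are placed by a double aromatic Claisen rearrangement of protocatechualdehyde bis(allyl ether). **12** comes from phloroacetophenone.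
4. Ring order: the B-ring substituents are installed first, then the chalcone alkene, and the heterocyclic C ring last.

Assumptions: the chalcone isomerase (recombinant *Medicago sativa* CHI, type I, from *E. coli*) accepts the lipophilic prenylated substrate. The enzyme is the asymmetric catalyst for C2. Reagents that contribute atoms are numbered as starting materials; bases, solvents and catalysts are not.

## Route

**Step 1**
Reactants: **1** 3,4-dihydroxybenzaldehyde; **2** allyl bromide
Product: **3** 3,4-bis(allyloxy)benzaldehyde
Conditions: **2** (2.5 equiv), K2CO3 (3 equiv), DMF, 60 °C, 12 h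
Reagents that add atoms: allyl bromide, C=CCBr
Why: Williamson O-alkylation of both phenols; the aldehyde is inert and no stereocenter is involved.

**Step 2**
Reactants: **3**
Product: **4** 2,5-diallyl-3,4-dihydroxybenzaldehyde
Conditions: N,N-diethylaniline, 200–210 °C (sealed tube or microwave), Ar, 3–6 h
Reagents that add atoms: none
Why: Double aromatic Claisen rearrangement. The 4-O-allyl group can only migrate to C5 and the 3-O-allyl group only to C2, because C3 and C4 are blocked by oxygen. The regiochemistry is therefore fixed.

**Step 3**
Reactants: **4**; **5** acetic anhydride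
Product: **6** 2,5-diallyl-3,4-diacetoxybenzaldehyde
Conditions: **5** (3 equiv), pyridine, cat. DMAP, CH2Cl2, 0 °C → rt, 3 h
Reagents that add atoms: acetic anhydride, CC(=O)OC(C)=O
Why: The catechol is capped as diacetate so that the free diol does not poison the Ru catalyst in the next step. This is a standard acetylation.

**Step 4**
Reactants: **6**; **7** 2-methyl-2-butene
Product: **8** 3,4-diacetoxy-2,5-bis(3-methylbut-2-enyl)benzaldehyde
Conditions: **7** (25 equiv), Grubbs II (5 mol%), 1,4-benzoquinone (10 mol%), CH2Cl2, 40 °C, sealed, 12 h
Reagents that add atoms: 2-methyl-2-butene, CC=C(C)C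
Why: Olefin cross-metathesis with a trisubstituted partner converts each terminal allyl arene into a linear prenyl arene; propene is lost. Benzoquinone suppresses Ru–H alkene isomerisation. The aldehyde and aryl acetates are tolerated.

**Step 5**
Reactants: **8**
Product: **9** 3,4-dihydroxy-2,5-bis(3-methylbut-2-enyl)benzaldehyde
Conditions: K2CO3 (2.5 equiv), MeOH (degassed), 0 °C → rt, 1 h, Ar; quench with sat. NH4Cl
Reagents that add atoms: none
Why: Transesterification (methanolysis) removes the phenolic acetates, leaving the prenyl alkenes and aldehyde untouched.

**Step 6**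
Reactants: **9**; **2** allyl bromide
Product: **10** 3,4-bis(allyloxy)-2,5-bis(3-methylbut-2-enyl)benzaldehyde
Conditions: **2** (3 equiv), K2CO3 (4 equiv), DMF, 60 °C, 12 h
Reagents that add atoms: allyl bromide, C=CCBr
Why: Williamson etherification. The allyl ethers are base-stable for the aldol step and can later be removed with Pd(0) under non-acidic conditions. This is needed because acid would cyclise the chalcone non-selectively.

**Step 7**
Reactants: **11** 2,4,6-trihydroxyacetophenone (phloroacetophenone); **2** allyl bromide
Product: **12** 1-[2-hydroxy-4,6-bis(allyloxy)phenyl]ethan-1-one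
Conditions: **2** (2.1 equiv), K2CO3 (2.3 equiv), acetone, reflux, 8 h; chromatography
Reagents that add atoms: allyl bromide, C=CCBr
Why: The 4-OH is the most acidic and reacts first. One ortho OH then reacts, while the other stays locked in a hydrogen bond with the carbonyl. This gives the 2-hydroxy-4,6-diether, separable from the mono- and tri-allyl by-products.

**Step 8**
Reactants: **10**; **12**
Product: **13** (E)-2′-hydroxy-3,4,4′,6′-tetrakis(allyloxy)-2,5-diprenylchalcone
Conditions: KOH (50% aq., ~6 equiv), EtOH, 0 °C → rt, 48 h, Ar, dark
Reagents that add atoms: none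
Why: Claisen–Schmidt aldol condensation. The chelated 2′-OH acetophenone enolises and adds to the aldehyde, and dehydration gives the thermodynamic E-enone. The protected B ring keeps the aldehyde electrophilic.

**Step 9**
Reactants: **13**
Product: **14** (E)-2′,3,4,4′,6′-pentahydroxy-2,5-diprenylchalcone
Conditions: Pd(PPh3)4 (12 mol%), K2CO3 (6 equiv), MeOH/THF (1:1, degassed), rt, 4 h, Ar, dark; quench to pH 6 with NH4Cl; rapid degassed filtration through short silica with 1 mM ascorbate; store at –20 °C under Ar
Reagents that add atoms: none (allyl groups leave as allyl methyl ether)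
Why: Tsuji–Trost deallylation of aryl allyl ethers. Methoxide is the allyl acceptor, the conditions are non-acidic so the chalcone does not cyclise racemically, and the C-prenyl groups and the enone are not touched. The only other source of racemic flavanone is slow phenolate cyclisation.

**Step 10**
Reactants: **14**
Product: **15** (2S)-sigmoidin A
Conditions: recombinant chalcone isomerase (CHI, EC 5.5.1.6), 50 mM potassium phosphate pH 7.0, 1 mM sodium ascorbate, 10% v/v DMSO (chalcone added as DMSO stock), 25 °C, N2, dark, 4–16 h; extract with EtOAc; RP-HPLC; chiral HPLC for ee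
Reagents that add atoms: none (isomerisation)
Why: The enzymatic intramolecular oxa-Michael addition (a 6-endo-trig closure) of the 2′-phenol onto the enone is held in one chalcone conformation in the active site and delivers the (2S)-flavanone. This sets C2 and is not scrambled afterwards, since the product is stable at neutral pH and the spontaneous racemic background is slow compared with catalysis.

## Compound list
1 | 3,4-dihydroxybenzaldehyde | O=Cc1ccc(O)c(O)c1 | starting material
2 | allyl bromide | C=CCBr | starting material
3 | 3,4-bis(allyloxy)benzaldehyde | O=Cc1ccc(OCC=C)c(OCC=C)c1 | intermediate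
4 | 2,5-diallyl-3,4-dihydroxybenzaldehyde | O=Cc1cc(CC=C)c(O)c(O)c1CC=C | intermediate
5 | acetic anhydride | CC(=O)OC(C)=O | starting material
6 | 2,5-diallyl-3,4-diacetoxybenzaldehyde | O=Cc1cc(CC=C)c(OC(C)=O)c(OC(C)=O)c1CC=C | intermediate
7 | 2-methyl-2-butene | CC=C(C)C | starting material
8 | 3,4-diacetoxy-2,5-diprenylbenzaldehyde | O=Cc1cc(CC=C(C)C)c(OC(C)=O)c(OC(C)=O)c1CC=C(C)C | intermediate
9 | 3,4-dihydroxy-2,5-diprenylbenzaldehyde | O=Cc1cc(CC=C(C)C)c(O)c(O)c1CC=C(C)C | intermediate
10 | 3,4-bis(allyloxy)-2,5-diprenylbenzaldehyde | O=Cc1cc(CC=C(C)C)c(OCC=C)c(OCC=C)c1CC=C(C)C | intermediate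
11 | 2,4,6-trihydroxyacetophenone | CC(=O)c1c(O)cc(O)cc1O | starting material
12 | 2-hydroxy-4,6-bis(allyloxy)acetophenone | CC(=O)c1c(O)cc(OCC=C)cc1OCC=C | intermediate
13 | tetra-O-allyl chalcone (E) | O=C(/C=C/c1cc(CC=C(C)C)c(OCC=C)c(OCC=C)c1CC=C(C)C)c1c(O)cc(OCC=C)cc1OCC=C | intermediate
14 | 2′,3,4,4′,6′-pentahydroxy-2,5-diprenylchalcone (E) | O=C(/C=C/c1cc(CC=C(C)C)c(O)c(O)c1CC=C(C)C)c1c(O)cc(O)cc1O | intermediate
15 | (2S)-sigmoidin A | CC(C)=CCc1cc([C@@H]2CC(=O)c3c(O)cc(O)cc3O2)c(CC=C(C)C)c(O)c1O | target

## Totals
Total steps: 10. Longest linear sequence: 9 steps (1 → 3 → 4 → 6 → 8 → 9 → 10 → 13 → 14 → 15; Steps 1–6, 8, 9, 10).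

## Three steps most likely to fail
1. **Step 10 (CHI cyclisation).** The bulky, lipophilic ortho-prenyl substrate may be poorly accepted, or the racemic background reaction may compete.
   Fallback: skip the enzyme. Run a bifunctional-organocatalyst-controlled (cinchona-squaramide) intramolecular oxa-Michael on tetra-allyl chalcone **13**. Then remove the allyl groups from the flavanone with Pd(PPh3)4/PhSiH3 under neutral conditions.
2. **Step 2 (double thermal Claisen).** The second rearrangement, into the hindered C2 position, may give decomposition or incomplete conversion at 200 °C.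
   Fallback: use differentiated protection and two separate Claisen sequences. Start from 4-benzyloxy-3-hydroxybenzaldehyde, allylate, rearrange to C2, and remove the benzyl group with BCl3/pentamethylbenzene. Then allylate the 4-OH and rearrange to C5.
3. **Step 9 (four-fold Pd deallylation of the chalcone).** Incomplete removal, oxidation of the prenylated catechol, or partial cyclisation to racemic flavanone can occur.
   Fallback: use a bis-MOM-protected B ring and A ring in the Claisen–Schmidt, then remove the MOM groups with HCl/MeOH. This cyclises to racemic sigmoidin A, which is resolved by preparative chiral-phase HPLC to give the (S)-enantiomer.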